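**Plan**
1. Retrosynthesis: the butenolide (from a 3-furyl group), the three esters and the C1 carbinol (from a ketone) are unmasked last; C4=C18 is cut by methylenation and C7–O/C8–O by dihydroxylation of a Δ7 alkene; ring A of the resulting 18-nor-1,4-dione is cut at C4–C5 and C1–C10.
2. Enabling feature: in ring A the carbinol carbon C1 and the sp2 carbon C4 (a masked ketone) stand 1,4 to each other on either side of the C5–C10 bond, and C5 is quaternary. C1–C4 therefore map onto a squarate cyclobutenone and C10=C5 onto a ring-B vinyl anion, so that thermal 4π-opening/6π-closure expands the four-membered ring by C10 and C5 to ring A.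
3. Ring B comes from a flat arene: 2,5-dimethylanisole → benzamide → Birch reductive methylation (C9) → side chain C11–C16 as a 3-furylethyl carbinol → enol triflate → bis-allylic oxidation (C6).
4. Forward order: ring B (cyclohexa-1,4-diene) → vinylstannane → squarate adduct → ring A (key step) → demethoxylation, Δ7 dihydroxylation, C4 methylenation, acylations, C1 reduction, furan → butenolide.
5. Stereochemistry: C9 by auxiliary-controlled alkylation; C11 and C6 by CBS reductions; C5 by the 6α-silyloxy group in the electrocyclization; C10 by ketonization to the trans-decalin; C7/C8 by β-face osmylation; C1 by electron-transfer reduction to the equatorial alcohol.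
6. Clerodane numbering is used (ring A: C1–C5, C10; ring B: C5–C10; side chain C11–C16; C17, C18, C19, C20 on C8, C4, C5, C9); α/β refer to the usual drawing with H-10 β.

Key step: step 15

Remark (assumption): the auxiliary enantiomer used in step 2 is taken to be the one that delivers the methyl group in step 3 to the enolate face that gives the C9 configuration drawn (C20 α), by the chelated-enolate model for such 2-methoxybenzamides.

**Route**

Step 1
Reactants: 1 2,5-dimethylanisole
Product: 3 2-methoxy-3,6-dimethylbenzoic acid, via (2-methoxy-3,6-dimethylphenyl)lithium 2 (not isolated)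
Conditions: sec-BuLi, TMEDA, Et2O, 0 °C → rt; CO2, −78 °C; aq HCl
Reagents that add atoms: carbon dioxide O=C=O
Why: Directed ortho-lithiation at the only free position ortho to the methoxy group, followed by carboxylation, gives the 2,6-disubstituted benzoic acid.

Step 2
Reactants: 3 2-methoxy-3,6-dimethylbenzoic acid
Product: 5 [2-(methoxymethyl)pyrrolidin-1-yl](2-methoxy-3,6-dimethylphenyl)methanone, via acid chloride 4 (not isolated)
Conditions: (COCl)2, DMF (cat.), CH2Cl2, rt; then enantiopure 2-(methoxymethyl)pyrrolidine, Et3N, 0 °C → rt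
Reagents that add atoms: 2-(methoxymethyl)pyrrolidine COCC1CCCN1
Why: Acid chloride formation and amidation attach the prolinol-ether auxiliary to the hindered acid.

Step 3
Reactants: 5 benzamide
Product: 7 [2-(methoxymethyl)pyrrolidin-1-yl][(1S)-2-methoxy-1,3,6-trimethylcyclohexa-2,5-dien-1-yl]methanone, via potassium amide enolate 6 (not isolated)
Conditions: K, NH3/THF, t-BuOH (1 equiv), −78 °C; piperylene; MeI, −78 °C
Reagents that add atoms: iodomethane CI
Why: Birch reductive alkylation dearomatizes the arene to a chelated amide enolate, which is methylated at the ipso carbon on the face set by the pyrrolidine auxiliary, creating the quaternary centre C9 (C20 α).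

Step 4
Reactants: 7 Birch amide
Product: 8 1-[(1S)-2-methoxy-1,3,6-trimethylcyclohexa-2,5-dien-1-yl]ethan-1-one
Conditions: MeLi, THF, 0 °C → rt; aq NH4Cl
Reagents that add atoms: methyllithium [Li]C
Why: Organolithium addition to the tertiary amide gives a tetrahedral adduct, stabilized by chelation to the methoxymethyl arm, that collapses to the methyl ketone only on work-up and releases the auxiliary.

Step 5
Reactants: 8 methyl ketone
Product: 9 2-(furan-3-yl)-1-[(1S)-2-methoxy-1,3,6-trimethylcyclohexa-2,5-dien-1-yl]ethan-1-one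
Conditions: 3-bromofuran, Pd2(dba)3 (cat.), Xantphos, NaOtBu, THF, 65 °C
Reagents that add atoms: 3-bromofuran Brc1ccoc1
Why: Palladium-catalysed ketone α-arylation; the methyl group is the only enolisable position (C9 is quaternary) and the less reactive product enolate should prevent a second arylation.

Step 6
Reactants: 9 furylmethyl ketone
Product: 10 (1S)-2-(furan-3-yl)-1-[(1R)-2-methoxy-1,3,6-trimethylcyclohexa-2,5-dien-1-yl]ethan-1-ol
Conditions: (R)-2-methyl-CBS-oxazaborolidine (cat.), BH3·SMe2, THF, −20 °C; MeOH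
Reagents that add atoms: none
Why: Corey–Bakshi–Shibata reduction with the quaternary C9 as the large and the furylmethyl group as the small substituent should deliver hydride to the face that gives the 11S carbinol under reagent control.

Step 7
Reactants: 10 carbinol
Product: 11 tert-butyl{(1S)-2-(furan-3-yl)-1-[(1R)-2-methoxy-1,3,6-trimethylcyclohexa-2,5-dien-1-yl]ethoxy}dimethylsilane
Conditions: TBSOTf, 2,6-lutidine, CH2Cl2, −78 → 0 °C
Reagents that add atoms: tert-butyldimethylsilyl triflate CC(C)(C)[Si](C)(C)OS(=O)(=O)C(F)(F)F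
Why: Silylation of the hindered neopentyl-type secondary alcohol with the silyl triflate protects C11–OH against the later organometallic steps.

Step 8
Reactants: 11 silyl ether
Product: 12 (6R)-6-[(1S)-1-(tert-butyldimethylsilyloxy)-2-(furan-3-yl)ethyl]-2,5,6-trimethylcyclohex-4-en-1-one (C10 ketone; epimers at C5)
Conditions: 1 M aq HCl, THF, 0 °C → rt
Reagents that add atoms: water O
Why: Acid hydrolysis of the methyl enol ether to the C10 ketone is done before C6 is oxygenated, so no allylic leaving group can be lost.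

Step 9
Reactants: 12 ketone
Product: 13 (6R)-6-[(1S)-1-(tert-butyldimethylsilyloxy)-2-(furan-3-yl)ethyl]-2,5,6-trimethylcyclohexa-1,4-dien-1-yl trifluoromethanesulfonate
Conditions: KN(SiMe3)2, THF, −78 °C; PhNTf2
Reagents that add atoms: N-phenylbis(trifluoromethanesulfonimide) O=S(=O)(N(c1ccccc1)S(=O)(=O)C(F)(F)F)C(F)(F)F
Why: C5–H is the only α-hydrogen (C9 is quaternary), so enolate triflation gives the tetrasubstituted C10=C5 enol triflate regiospecifically and removes the C5 stereocentre.

Step 10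
Reactants: 13 enol triflate
Product: 14 (6R)-6-[(1S)-1-(tert-butyldimethylsilyloxy)-2-(furan-3-yl)ethyl]-2,5,6-trimethyl-3-oxocyclohexa-1,4-dien-1-yl trifluoromethanesulfonate
Conditions: pyridinium dichromate (C5H5NH)2Cr2O7, t-BuOOH, Celite, benzene, 10 °C → rt
Reagents that add atoms: tert-butyl hydroperoxide CC(C)(C)OO
Why: Allylic oxidation of the doubly allylic C6 methylene (the weakest C–H bond of the cyclohexa-1,4-diene) should give the cross-conjugated dienone, as is usual for Birch-derived 1,4-dienes.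

Step 11
Reactants: 14 dienone
Product: 15 (3S,6R)-6-[(1S)-1-(tert-butyldimethylsilyloxy)-2-(furan-3-yl)ethyl]-3-hydroxy-2,5,6-trimethylcyclohexa-1,4-dien-1-yl trifluoromethanesulfonate (6α-OH)
Conditions: (R)-2-methyl-CBS-oxazaborolidine (cat.), catecholborane, toluene, −78 °C
Reagents that add atoms: none
Why: CBS 1,2-reduction in which the α-methyl-substituted vinyl arm (C5) acts as the large and the unsubstituted arm (C7) as the small group should give the 6S (6α) alcohol under reagent control.

Step 12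
Reactants: 15 dienol
Product: 16 (3S,6R)-3-(tert-butyldimethylsilyloxy)-6-[(1S)-1-(tert-butyldimethylsilyloxy)-2-(furan-3-yl)ethyl]-2,5,6-trimethylcyclohexa-1,4-dien-1-yl trifluoromethanesulfonate
Conditions: TBSCl, imidazole, DMF, rt
Reagents that add atoms: tert-butyldimethylsilyl chloride CC(C)(C)[Si](C)(C)Cl
Why: Base-mediated silylation protects the acid-sensitive bis-allylic alcohol and installs the bulky 6α-substituent that later directs the ring closure.

Step 13
Reactants: 16 bis-silyl enol triflate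
Product: 17 tert-butyl{[(1S,4R)-4-[(1S)-1-(tert-butyldimethylsilyloxy)-2-(furan-3-yl)ethyl]-2,4,5-trimethyl-3-(trimethylstannyl)cyclohexa-2,5-dien-1-yl]oxy}dimethylsilane
Conditions: (Me3Sn)2, Pd(PPh3)4 (cat.), LiCl, THF, 65 °C
Reagents that add atoms: hexamethylditin C[Sn](C)(C)[Sn](C)(C)C
Why: Palladium-catalysed stannylation of the enol triflate (Stille-type coupling with the ditin) turns the C10 electrophile into the precursor of a vinyl nucleophile.

Step 14
Reactants: 17 vinylstannane; 18 dimethyl squarate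
Product: 20 4-hydroxy-2,3-dimethoxy-4-(ring-B dienyl)cyclobut-2-en-1-one (ring B as in 17; carbinol epimers), via vinyllithium 19 (not isolated)
Conditions: MeLi, THF, −78 °C; then 18, −78 °C; aq NH4Cl
Reagents that add atoms: none
Why: Tin–lithium exchange followed by 1,2-addition of the vinyllithium to a squarate carbonyl, the standard entry to 4-hydroxycyclobutenones, forms the C1–C10 bond; the new carbinol centre is lost in the next step.

Step 15
Reactants: 20 squarate adduct
Product: 23 (11S)-6α,11-bis(tert-butyldimethylsilyloxy)-2,3-dimethoxy-15,16-epoxy-18-nor-neo-cleroda-2,7,13(16),14-tetraene-1,4-dione (10β-H), via dienylketene 21 (not isolated), via hydroxy-dienone 22 (not isolated)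
Conditions: toluene (degassed), 110 °C; then DBU (cat.), rt
Reagents that add atoms: none
Why: Heating opens the cyclobutenone by conrotatory 4π-electrocyclic cleavage of the C1–C4 σ-bond, the hydroxyl on C1 rotating outward so that the ring-B alkenyl group points inward (21), and the ketene carbon C4 then closes on C5 by 6π-disrotatory electrocyclization to 22, whose dienol ketonizes at C10. The closest known reaction type is the thermal ring expansion (Moore rearrangement) of squarate-derived 4-alkenyl-4-hydroxycyclobutenones to hydroquinones, quinones or, with a fully substituted alkene terminus, cyclohexene-1,4-diones. Ring A (C1–C5, C10) is closed by this 6π-electrocyclization through the new C4–C5 bond, so the four-membered ring C1–C4 is expanded by the two atoms C10 and C5. C5 is set by approach of the ketene to the C10=C5 bond of the flat cyclohexa-1,4-diene anti to the allylic 6α-silyloxy group, that is from the β-face, which leaves C19 α. C10 is set by protonation α to the C1 carbonyl on the β-face, away from the two α-methyls C19 and C20, to give the trans-fused dione, and DBU should converge any cis epimer. The step needs outward rotation of the hydroxyl, 6π-closure in preference to capture of the ketene by that hydroxyl, and β-face selectivity; these rest on the oxygen donor at C1, the s-cis dienyl geometry fixed by the ring-B vinyl group, and the C6 substituent.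

Step 16
Reactants: 23 dimethoxy ene-dione
Product: 24 (11S)-6α,11-bis(tert-butyldimethylsilyloxy)-15,16-epoxy-18-nor-neo-cleroda-7,13(16),14-triene-1,4-dione
Conditions: SmI2 (excess), MeOH, THF, −78 → 0 °C
Reagents that add atoms: none
Why: Electron-transfer reduction of the ene-dione to its bis-enolate, then reductive cleavage of the two α-methoxy ketones (the known reduction of α-hetero-substituted ketones by SmI2), removes both helper methoxy groups and leaves the saturated 1,4-dione.

Step 17
Reactants: 24 1,4-dione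
Product: 25 (11S)-6α,11-bis(tert-butyldimethylsilyloxy)-7β,8β-dihydroxy-15,16-epoxy-18-nor-neo-cleroda-13(16),14-diene-1,4-dione
Conditions: OsO4 (cat.), N-methylmorpholine N-oxide, acetone/H2O, rt
Reagents that add atoms: N-methylmorpholine N-oxide C[N+]1([O-])CCOCC1; water O
Why: syn-Dihydroxylation of the trisubstituted Δ7 alkene from the β-face, anti to the allylic 6α-silyloxy group and to the axial α-methyls C19 and C20, should set 7β-OH and 8β-OH (C17 α); furans are known to survive catalytic osmylation.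

Step 18
Reactants: 25 diol dione
Product: 26 (11S)-6α,11-bis(tert-butyldimethylsilyloxy)-7β,8β-dihydroxy-15,16-epoxy-neo-cleroda-4(18),13(16),14-trien-1-one
Conditions: Ph3PCH3Br, KOtBu, THF, 0 °C → rt
Reagents that add atoms: methyltriphenylphosphonium bromide C[P+](c1ccccc1)(c1ccccc1)c1ccccc1.[Br-]
Why: Wittig methylenation should take place at C4, whose carbonyl is open to axial attack from the β-face, rather than at C1, whose carbonyl is shielded by C10 standing between the quaternary carbons C5 and C9.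

Step 19
Reactants: 26 exo-methylene ketone diol
Product: 27 (11S)-6α,11-bis(tert-butyldimethylsilyloxy)-8β-hydroxy-7β-isobutyryloxy-15,16-epoxy-neo-cleroda-4(18),13(16),14-trien-1-one
Conditions: i-PrCOCl, pyridine, DMAP (cat.), CH2Cl2, 0 °C → rt
Reagents that add atoms: isobutyryl chloride CC(C)C(=O)Cl
Why: Acylation of the secondary 7β-hydroxyl; the tertiary 8β-hydroxyl does not react under these conditions.

Step 20
Reactants: 27 isobutyrate
Product: 28 (11S)-6α,8β,11-trihydroxy-7β-isobutyryloxy-15,16-epoxy-neo-cleroda-4(18),13(16),14-trien-1-one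
Conditions: HF·pyridine, pyridine, THF, 0 °C → rt
Reagents that add atoms: none
Why: Fluoride cleavage of both silyl ethers under weakly acidic, buffered conditions, which should suppress migration of the C7 ester to the freed C6 hydroxyl.

Step 21
Reactants: 28 triol
Product: 29 (11S)-6α,11-diacetoxy-8β-hydroxy-7β-isobutyryloxy-15,16-epoxy-neo-cleroda-4(18),13(16),14-trien-1-one
Conditions: Ac2O, pyridine, DMAP (cat.), CH2Cl2, rt
Reagents that add atoms: acetic anhydride CC(=O)OC(C)=O
Why: Acetylation of the two secondary hydroxyls at C6 and C11; the tertiary C8 hydroxyl is inert and C1, still a ketone, needs no protecting group.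

Step 22
Reactants: 29 diacetate ketone
Product: 30 (11S)-6α,11-diacetoxy-1β,8β-dihydroxy-7β-isobutyryloxy-15,16-epoxy-neo-cleroda-4(18),13(16),14-triene
Conditions: SmI2, HMPA, i-PrOH, THF, −20 °C
Reagents that add atoms: none
Why: Electron-transfer (ketyl) reduction should give the more stable equatorial 1β-alcohol (a 1α-hydroxyl would be syn-diaxial to C19), whereas hydride reagents would attack from the β-face; esters, furan and the exocyclic alkene are inert.

Step 23
Reactants: 30 furan
Product: 32 (11S)-6α,11-diacetoxy-1β,8β,16-trihydroxy-7β-isobutyryloxy-neo-cleroda-4(18),13-dien-15,16-olide (C16 epimers), via furan endoperoxide 31 (not isolated)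
Conditions: O2, hν, tetraphenylporphyrin (cat.), i-Pr2NEt, CH2Cl2, −78 °C
Reagents that add atoms: oxygen O=O
Why: [4+2] cycloaddition of singlet oxygen to the furan, then base-induced Kornblum–DeLaMare fragmentation with removal of the less hindered H-15, gives the 16-hydroxy-15,16-olide; the hindered exocyclic alkene reacts far more slowly in the ene mode.

Step 24
Reactants: 32 hydroxybutenolide
Product: 33 CNP0254453.1, (11S)-6α,11-diacetoxy-1β,8β-dihydroxy-7β-isobutyryloxy-neo-cleroda-4(18),13-dien-15,16-olide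
Conditions: NaBH4, EtOH, 0 °C; then dil. HCl
Reagents that add atoms: none
Why: Borohydride reduces the lactol (a masked C16 aldehyde) to the hydroxy acid, which relactonizes to the 15,16-butenolide; the esters should survive the short exposure at 0 °C.

**Compound list**

1 | 2,5-dimethylanisole | COc1cc(C)ccc1C | starting material
2 | (2-methoxy-3,6-dimethylphenyl)lithium | COc1c(C)ccc(C)c1[Li] | intermediate
3 | 2-methoxy-3,6-dimethylbenzoic acid | COc1c(C)ccc(C)c1C(=O)O | intermediate
4 | 2-methoxy-3,6-dimethylbenzoyl chloride | COc1c(C)ccc(C)c1C(Cl)=O | intermediate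
5 | [2-(methoxymethyl)pyrrolidin-1-yl](2-methoxy-3,6-dimethylphenyl)methanone (one enantiomer; the SMILES in step 2 and for 5–7 omit the configuration of the auxiliary) | COCC1CCCN1C(=O)c1c(C)ccc(C)c1OC | intermediate
6 | potassium amide enolate of the 1,4-dihydrobenzamide | COCC1CCCN1C(O[K])=C1C(C)=CCC(C)=C1OC | intermediate
7 | [2-(methoxymethyl)pyrrolidin-1-yl][(1S)-2-methoxy-1,3,6-trimethylcyclohexa-2,5-dien-1-yl]methanone | COC1=C(C)CC=C(C)[C@]1(C)C(=O)N1CCCC1COC | intermediate
8 | 1-[(1S)-2-methoxy-1,3,6-trimethylcyclohexa-2,5-dien-1-yl]ethan-1-one | COC1=C(C)CC=C(C)[C@]1(C)C(C)=O | intermediate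
9 | 2-(furan-3-yl)-1-[(1S)-2-methoxy-1,3,6-trimethylcyclohexa-2,5-dien-1-yl]ethan-1-one | COC1=C(C)CC=C(C)[C@]1(C)C(=O)Cc1ccoc1 | intermediate
10 | (1S)-2-(furan-3-yl)-1-[(1R)-2-methoxy-1,3,6-trimethylcyclohexa-2,5-dien-1-yl]ethan-1-ol | COC1=C(C)CC=C(C)[C@]1(C)[C@@H](O)Cc1ccoc1 | intermediate
11 | tert-butyldimethylsilyl ether of 10 | COC1=C(C)CC=C(C)[C@]1(C)[C@@H](O[Si](C)(C)C(C)(C)C)Cc1ccoc1 | intermediate
12 | (6R)-6-[(1S)-1-(tert-butyldimethylsilyloxy)-2-(furan-3-yl)ethyl]-2,5,6-trimethylcyclohex-4-en-1-one (C5 epimers) | O=C1C(C)CC=C(C)[C@]1(C)[C@@H](O[Si](C)(C)C(C)(C)C)Cc1ccoc1 | intermediate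
13 | (6R)-6-[(1S)-1-(tert-butyldimethylsilyloxy)-2-(furan-3-yl)ethyl]-2,5,6-trimethylcyclohexa-1,4-dien-1-yl triflate | O=S(=O)(OC1=C(C)CC=C(C)[C@]1(C)[C@@H](O[Si](C)(C)C(C)(C)C)Cc1ccoc1)C(F)(F)F | intermediate
14 | (6R)-6-[(1S)-1-(tert-butyldimethylsilyloxy)-2-(furan-3-yl)ethyl]-2,5,6-trimethyl-3-oxocyclohexa-1,4-dien-1-yl triflate | O=C1C=C(C)[C@](C)([C@@H](O[Si](C)(C)C(C)(C)C)Cc2ccoc2)C(OS(=O)(=O)C(F)(F)F)=C1C | intermediate
15 | (3S,6R)-3-hydroxy analogue of 14 (6α-OH) | O[C@H]1C=C(C)[C@](C)([C@@H](O[Si](C)(C)C(C)(C)C)Cc2ccoc2)C(OS(=O)(=O)C(F)(F)F)=C1C | intermediate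
16 | (3S,6R)-3-(tert-butyldimethylsilyloxy) enol triflate | CC(C)(C)[Si](C)(C)O[C@H]1C=C(C)[C@](C)([C@@H](O[Si](C)(C)C(C)(C)C)Cc2ccoc2)C(OS(=O)(=O)C(F)(F)F)=C1C | intermediate
17 | ring-B C10 trimethylstannane (1S,4R; side chain 1S) | CC(C)(C)[Si](C)(C)O[C@H]1C=C(C)[C@](C)([C@@H](O[Si](C)(C)C(C)(C)C)Cc2ccoc2)C([Sn](C)(C)C)=C1C | intermediate
18 | dimethyl squarate (3,4-dimethoxycyclobut-3-ene-1,2-dione) | COC1=C(OC)C(=O)C1=O | starting material
19 | ring-B C10 vinyllithium | CC(C)(C)[Si](C)(C)O[C@H]1C=C(C)[C@](C)([C@@H](O[Si](C)(C)C(C)(C)C)Cc2ccoc2)C([Li])=C1C | intermediate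
20 | 4-hydroxy-2,3-dimethoxy-4-(ring-B dienyl)cyclobut-2-en-1-one | CC(C)(C)[Si](C)(C)O[C@H]1C=C(C)[C@](C)([C@@H](O[Si](C)(C)C(C)(C)C)Cc2ccoc2)C(C2(O)C(OC)=C(OC)C2=O)=C1C | intermediate
21 | (Z)-dienylketene from ring opening of 20 | O=C=C(OC)/C(OC)=C(O)\C1=C(C)[C@@H](O[Si](C)(C)C(C)(C)C)C=C(C)[C@]1(C)[C@@H](O[Si](C)(C)C(C)(C)C)Cc1ccoc1 | intermediate
22 | 1-hydroxy-2,3-dimethoxy-1(10),2-dien-4-one (dienol of 23) | O=C1C(OC)=C(OC)C(O)=C2[C@@]1(C)[C@@H](O[Si](C)(C)C(C)(C)C)C=C(C)[C@]2(C)[C@@H](O[Si](C)(C)C(C)(C)C)Cc1ccoc1 | intermediate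
23 | (11S)-6α,11-bis(tert-butyldimethylsilyloxy)-2,3-dimethoxy-15,16-epoxy-18-nor-neo-cleroda-2,7,13(16),14-tetraene-1,4-dione | O=C1C(OC)=C(OC)C(=O)[C@H]2[C@@]1(C)[C@@H](O[Si](C)(C)C(C)(C)C)C=C(C)[C@]2(C)[C@@H](O[Si](C)(C)C(C)(C)C)Cc1ccoc1 | intermediate
24 | (11S)-6α,11-bis(tert-butyldimethylsilyloxy)-15,16-epoxy-18-nor-neo-cleroda-7,13(16),14-triene-1,4-dione | O=C1CCC(=O)[C@H]2[C@@]1(C)[C@@H](O[Si](C)(C)C(C)(C)C)C=C(C)[C@]2(C)[C@@H](O[Si](C)(C)C(C)(C)C)Cc1ccoc1 | intermediate
25 | 7β,8β-diol of 24 | O=C1CCC(=O)[C@H]2[C@@]1(C)[C@@H](O[Si](C)(C)C(C)(C)C)[C@H](O)[C@](C)(O)[C@]2(C)[C@@H](O[Si](C)(C)C(C)(C)C)Cc1ccoc1 | intermediate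
26 | (11S)-6α,11-bis(tert-butyldimethylsilyloxy)-7β,8β-dihydroxy-15,16-epoxy-neo-cleroda-4(18),13(16),14-trien-1-one | C=C1CCC(=O)[C@H]2[C@@]1(C)[C@@H](O[Si](C)(C)C(C)(C)C)[C@H](O)[C@](C)(O)[C@]2(C)[C@@H](O[Si](C)(C)C(C)(C)C)Cc1ccoc1 | intermediate
27 | 7β-isobutyrate of 26 | C=C1CCC(=O)[C@H]2[C@@]1(C)[C@@H](O[Si](C)(C)C(C)(C)C)[C@H](OC(=O)C(C)C)[C@](C)(O)[C@]2(C)[C@@H](O[Si](C)(C)C(C)(C)C)Cc1ccoc1 | intermediate
28 | (11S)-6α,8β,11-trihydroxy-7β-isobutyryloxy-15,16-epoxy-neo-cleroda-4(18),13(16),14-trien-1-one | C=C1CCC(=O)[C@H]2[C@@]1(C)[C@@H](O)[C@H](OC(=O)C(C)C)[C@](C)(O)[C@]2(C)[C@@H](O)Cc1ccoc1 | intermediate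
29 | (11S)-6α,11-diacetoxy-8β-hydroxy-7β-isobutyryloxy-15,16-epoxy-neo-cleroda-4(18),13(16),14-trien-1-one | C=C1CCC(=O)[C@H]2[C@@]1(C)[C@@H](OC(C)=O)[C@H](OC(=O)C(C)C)[C@](C)(O)[C@]2(C)[C@H](Cc1ccoc1)OC(C)=O | intermediate
30 | (11S)-6α,11-diacetoxy-1β,8β-dihydroxy-7β-isobutyryloxy-15,16-epoxy-neo-cleroda-4(18),13(16),14-triene | C=C1CC[C@@H](O)[C@H]2[C@@]1(C)[C@@H](OC(C)=O)[C@H](OC(=O)C(C)C)[C@](C)(O)[C@]2(C)[C@H](Cc1ccoc1)OC(C)=O | intermediate
31 | furan endoperoxide of 30 | C=C1CC[C@@H](O)[C@H]2[C@@]1(C)[C@@H](OC(C)=O)[C@H](OC(=O)C(C)C)[C@](C)(O)[C@]2(C)[C@H](CC1=CC2OOC1O2)OC(C)=O | intermediate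
32 | 16-hydroxy-15,16-olide (C16 epimers) | C=C1CC[C@@H](O)[C@H]2[C@@]1(C)[C@@H](OC(C)=O)[C@H](OC(=O)C(C)C)[C@](C)(O)[C@]2(C)[C@H](CC1=CC(=O)OC1O)OC(C)=O | intermediate
33 | CNP0254453.1 | C=C1CC[C@@H](O)[C@H]2[C@@]1(C)[C@@H](OC(C)=O)[C@H](OC(=O)C(C)C)[C@](C)(O)[C@]2(C)[C@H](CC1=CC(=O)OC1)OC(C)=O | target

**Count and risks**

Total step count: 24. Longest linear sequence: 24 steps (1 → 33; 18 is commercial).

Steps most likely to fail:

Step 15. The ketene may be captured by the free C1 hydroxyl (lactonization) before it closes on the fully substituted C5; face selectivity at C5 may be incomplete; ketonization may give cis-fusion. Fallback, from 17 and 18: after tin–lithium exchange and addition to 18, the lithium alkoxide is silylated in the flask (Me3SiCl) to give the 4-(trimethylsilyloxy)cyclobutenone F1. Thermolysis (toluene, 110 °C) then gives the isolable, regiodefined silyl dienol ether F2 with no hydroxyl left to trap the ketene. Protodesilylation with Bu4NF/AcOH at −78 °C protonates C10 under kinetic control from the β-face and returns to 23.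

Step 10. The chromium–peroxide system may oxidize the furan or the furylic C12 methylene in competition with C6–H abstraction. Fallback, from 12: dehydrogenation with IBX (DMSO, 70 °C) gives the linear dienone F3. Nucleophilic epoxidation (t-BuOOH, DBU) of its α,β-bond, anti to the C9 side chain, gives the 5α,6α-epoxy ketone F4. SmI2 (THF/MeOH, −90 °C) opens it to the 6α-hydroxy ketone F5, and silylation (TBSOTf, 2,6-lutidine) gives the bis-silyl ketone F6. Enolate triflation (KN(SiMe3)2, PhNTf2) returns to 16; the C6 configuration then rests on substrate control in the epoxidation instead of the CBS step.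

Step 22. Diastereoselectivity may be poor, or the axial 1α-alcohol may form. Fallback, from 29: NaBH4 (MeOH, 0 °C), which is expected to attack from the β-face, gives the 1α-alcohol F7. Mitsunobu inversion (Ph3P, diisopropyl azodicarboxylate, ClCH2CO2H) gives the 1β-chloroacetate F8. Selective removal of the chloroacetyl group with thiourea/NaHCO3, which leaves the acetates and the isobutyrate, returns to 30.

**Further compounds**

F1 | step 15 | 4-(trimethylsilyloxy)-2,3-dimethoxy-4-(ring-B dienyl)cyclobut-2-en-1-one | CC(C)(C)[Si](C)(C)O[C@H]1C=C(C)[C@](C)([C@@H](O[Si](C)(C)C(C)(C)C)Cc2ccoc2)C(C2(O[Si](C)(C)C)C(OC)=C(OC)C2=O)=C1C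
F2 | step 15 | 1-(trimethylsilyloxy)-2,3-dimethoxy-1(10),2-dien-4-one (silyl dienol ether of 23) | O=C1C(OC)=C(OC)C(O[Si](C)(C)C)=C2[C@@]1(C)[C@@H](O[Si](C)(C)C(C)(C)C)C=C(C)[C@]2(C)[C@@H](O[Si](C)(C)C(C)(C)C)Cc1ccoc1
F3 | step 10 | (6R)-6-[(1S)-1-(tert-butyldimethylsilyloxy)-2-(furan-3-yl)ethyl]-2,5,6-trimethylcyclohexa-2,4-dien-1-one | O=C1C(C)=CC=C(C)[C@]1(C)[C@@H](O[Si](C)(C)C(C)(C)C)Cc1ccoc1
F4 | step 10 | 5α,6α-epoxide of F3 | O=C1[C@@]2(C)O[C@H]2C=C(C)[C@]1(C)[C@@H](O[Si](C)(C)C(C)(C)C)Cc1ccoc1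
F5 | step 10 | 6α-hydroxy ketone (C5 epimers) | O=C1C(C)[C@@H](O)C=C(C)[C@]1(C)[C@@H](O[Si](C)(C)C(C)(C)C)Cc1ccoc1
F6 | step 10 | 6α-(tert-butyldimethylsilyloxy) ketone (C5 epimers) | O=C1C(C)[C@@H](O[Si](C)(C)C(C)(C)C)C=C(C)[C@]1(C)[C@@H](O[Si](C)(C)C(C)(C)C)Cc1ccoc1
F7 | step 22 | 1α-epimer of 30 | C=C1CC[C@H](O)[C@H]2[C@@]1(C)[C@@H](OC(C)=O)[C@H](OC(=O)C(C)C)[C@](C)(O)[C@]2(C)[C@H](Cc1ccoc1)OC(C)=O
F8 | step 22 | 1β-chloroacetate of 30 | C=C1CC[C@@H](OC(=O)CCl)[C@H]2[C@@]1(C)[C@@H](OC(C)=O)[C@H](OC(=O)C(C)C)[C@](C)(O)[C@]2(C)[C@H](Cc1ccoc1)OC(C)=O
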